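## Retrosynthetic overview

1. The target is traced back, through global acid deprotection and a Stille allylation at C2', to the 2'-bromoflavanone 16 (A ring as MOM ethers, B ring as tert-butyl carbonates).
2. Key disconnection: both bonds that tie the pyranone ring to the A ring (O1–C8a and C4–C4a) are cut, giving the (S)-4-aryl-oxetan-2-one 13 and 3,5-bis(methoxymethoxy)benzyne 14 (from silyl triflate 9). In the forward sense the aryne C≡C is inserted into the O1–C4 bond, so the four-membered ring (O1, C2, C3, C4) grows to the six-membered ring (O1, C2, C3, C4, C4a, C8a).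
3. Enabling feature: the strained acyl–oxygen bond O1–C4 of the oxetanone, with a nucleophilic ring oxygen next to an electrophilic carbonyl carbon. It is matched to an aryne polarised by the alkoxy group next to the triple bond (the later C5–O). The electron-poor B ring (carbonates, ortho Br) keeps the benzylic C2–O1 bond intact, so C2 is carried through with retention.
4. Lactone 13 comes from aldehyde 12 and ketene by a catalytic asymmetric [2+2] cycloaddition, which sets C2. The side chain comes from neryl acetate, which fixes the alkene geometry.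
5. Ring order: A and B rings are bought as benzenoids; the oxetanone is made in step 7 and expanded to the pyranone C ring in step 8; no other ring is formed.

Key step: step 8

Assumption 1: the side-chain alkene is taken exactly as written in the SMILES (C3-methyl trans to the benzylic CH2, i.e. the Z, neryl-type geometry), so neryl acetate is the starting material; geranyl acetate in the same sequence would give the E isomer.

Assumption 2: the sense of induction of the alkaloid catalyst in step 7 is taken by analogy; O-TMS-quinidine is written for the (S)-lactone, and the pseudoenantiomeric O-TMS-quinine is used instead if the opposite sense is found.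

## Route

Step 1
Reactants: 1 phloroglucinol (benzene-1,3,5-triol)
Product: 2 3,5-bis(methoxymethoxy)phenol
Conditions: MOMCl (2.1 equiv), iPr2NEt, DMF, 0 °C to rt; chromatographic separation from mono- and tris-ethers
Reagents that add atoms: chloromethyl methyl ether, COCCl
Why: O-alkylation of the three equivalent phenols (acetal protection) is statistical, and the bis-ether should be separable while the other ethers are recycled by acid hydrolysis.

Step 2
Reactants: 2 3,5-bis(methoxymethoxy)phenol
Product: 3 3,5-bis(methoxymethoxy)phenyl N-isopropylcarbamate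
Conditions: i-PrNCO, Et3N (cat.), CH2Cl2, rt
Reagents that add atoms: isopropyl isocyanate, CC(C)N=C=O
Why: Base-catalysed addition of the phenol to the isocyanate should give the N–H carbamate, a strong ortho-directing group that can later be removed under mild conditions.

Step 3
Reactants: 3 3,5-bis(methoxymethoxy)phenyl N-isopropylcarbamate
Product: 7 3,5-bis(methoxymethoxy)-2-(trimethylsilyl)phenyl N-isopropylcarbamate, via N-silyl carbamate 4 (not isolated), via aryllithium 5 (not isolated), via bis-silyl carbamate 6 (not isolated)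
Conditions: TBSOTf, TMEDA, Et2O, 0 °C to rt; n-BuLi, TMEDA, −78 °C; TMSCl, −78 °C to rt; aq. NaHSO4
Reagents that add atoms: chlorotrimethylsilane, C[Si](C)(C)Cl
Why: Directed ortho-metalation: after N-silylation the O-carbamate and the neighbouring OMOM group cooperate to direct lithiation to C2 (C2 and C6 are equivalent), TMSCl traps the aryllithium and the aqueous work-up removes the N-silyl group.

Step 4
Reactants: 7 3,5-bis(methoxymethoxy)-2-(trimethylsilyl)phenyl N-isopropylcarbamate
Product: 9 3,5-bis(methoxymethoxy)-2-(trimethylsilyl)phenyl trifluoromethanesulfonate, via silyl phenoxide 8 (not isolated)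
Conditions: DBU, Et2NH, MeCN, 40 °C; then PhNTf2, rt
Reagents that add atoms: N-phenyl-bis(trifluoromethanesulfonimide), O=S(=O)(N(c1ccccc1)S(=O)(=O)C(F)(F)F)C(F)(F)F
Why: The N–H carbamate is cleaved by E1cB elimination (the isocyanate is trapped as a urea) and the phenoxide is triflated in the same pot, the standard access to 2-silylaryl triflate aryne precursors.

Step 5
Reactants: 10 2-bromo-3-hydroxy-4-methoxybenzaldehyde
Product: 11 2-bromo-3,4-dihydroxybenzaldehyde
Conditions: BBr3, CH2Cl2, −78 °C to rt; H2O
Reagents that add atoms: none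
Why: Lewis-acid cleavage of the aryl methyl ether by BBr3 should free the catechol without touching the aldehyde or the aryl bromide.

Step 6
Reactants: 11 2-bromo-3,4-dihydroxybenzaldehyde
Product: 12 2-bromo-3,4-bis[(tert-butoxycarbonyl)oxy]benzaldehyde
Conditions: Boc2O (2.4 equiv), DMAP (cat.), THF, 0 °C to rt
Reagents that add atoms: di-tert-butyl dicarbonate, CC(C)(C)OC(=O)OC(=O)OC(C)(C)C
Why: DMAP-catalysed O-acylation gives the bis-carbonate, which is acid-labile, makes the aldehyde more electrophilic and lowers the donor ability of the B ring so that the later benzylic C–O bond does not ionise.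

Step 7
Reactants: 12 2-bromo-3,4-bis[(tert-butoxycarbonyl)oxy]benzaldehyde
Product: 13 (S)-4-{2-bromo-3,4-bis[(tert-butoxycarbonyl)oxy]phenyl}oxetan-2-one
Conditions: AcCl (slow addition), iPr2NEt, O-TMS-quinidine (10 mol %), LiClO4, CH2Cl2/Et2O, −78 to −40 °C
Reagents that add atoms: acetyl chloride, CC(Cl)=O
Why: Cinchona-alkaloid/Lewis-acid-catalysed ketene–aldehyde [2+2] cycloaddition (acyl halide–aldehyde cyclocondensation): the chiral ammonium enolate formed from in-situ ketene adds to the Li+-activated aldehyde through a closed transition state and the aldolate lactonises, so the alkaloid sets the C4 stereocentre (the later C2) by catalyst control.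

Step 8
Reactants: 13 (S)-4-{2-bromo-3,4-bis[(tert-butoxycarbonyl)oxy]phenyl}oxetan-2-one; 9 3,5-bis(methoxymethoxy)-2-(trimethylsilyl)phenyl trifluoromethanesulfonate
Product: 16 (S)-2-{2-bromo-3,4-bis[(tert-butoxycarbonyl)oxy]phenyl}-5,7-bis(methoxymethoxy)chroman-4-one, via aryne 14 (not isolated), via oxetanium zwitterion 15 (not isolated)
Conditions: CsF (3 equiv, anhydrous), MeCN/toluene (1:1), rt, slow addition of 9 (1.5–2 equiv) to 13
Reagents that add atoms: none
Why: Proposed new method: fluoride-induced 1,2-elimination of 9 gives aryne 14, and the ring oxygen O1 of the β-lactone, which is unusually ether-like because the four-membered ring curtails its conjugation with the carbonyl group, adds to the aryne carbon remote from the flanking OMOM group to give the O-aryl oxetanium/aryl carbanion zwitterion 15. The carbanion, held next to the now strongly activated carbonyl carbon C4, adds to it and the adduct collapses with cleavage of the strained O1–C4 bond, so the aryne C=C is inserted into the acyl–oxygen σ-bond. The closest known reaction types are the aryne σ-insertions into the N–C(O) bond of β-lactams and cyclic ureas (two-carbon ring expansion), into the C–O bond of carboxylic acids and into the C–C bond of β-keto esters (acyl-alkylation). The only ring closed is the pyranone ring, by two-atom ring expansion of the oxetanone: O1–C8a by nucleophilic addition to the aryne, C4–C4a by intramolecular 1,2-addition of the aryl anion to the acyl carbon followed by opening of the four-membered ring. No new stereocentre is made, and C2 keeps its S configuration because neither the C2–O1 nor the C2–C3 bond is broken. The step needs the O1-to-C8a/acyl-to-C4a regiochemistry, secured by the polarisation of 14 by the alkoxy group next to the triple bond, and attack by the ring oxygen without ionisation of the benzylic C2–O1 bond, secured by the carbonate groups and the ortho bromine that make the B ring electron-poor.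

Step 9
Reactants: 17 neryl acetate [(2Z)-3,7-dimethylocta-2,6-dien-1-yl acetate]
Product: 20 (Z)-3,7-dimethyloct-2-ene-1,7-diol, via organomercurial 18 (not isolated), via hydroxy acetate 19 (not isolated)
Conditions: Hg(OAc)2, THF/H2O (1:1), rt; 3 M NaOH, NaBH4, 0 °C; crude, K2CO3, MeOH, rt
Reagents that add atoms: water, O
Why: Markovnikov oxymercuration–demercuration should hydrate only the electron-rich C6=C7 bond (the C2=C3 bond is deactivated by the allylic acetate and its Z geometry is untouched), and methanolysis then removes the acetate.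

Step 10
Reactants: 20 (Z)-3,7-dimethyloct-2-ene-1,7-diol
Product: 21 (Z)-8-chloro-2,6-dimethyloct-6-en-2-ol
Conditions: NCS, Me2S, CH2Cl2, −30 to 0 °C
Reagents that add atoms: N-chlorosuccinimide, O=C1CCC(=O)N1Cl
Why: Corey–Kim chlorination converts the primary allylic alcohol through its alkoxysulfonium salt into the chloride under neutral conditions, without allylic transposition or Z/E isomerisation and without reaction at the tertiary alcohol.

Step 11
Reactants: 21 (Z)-8-chloro-2,6-dimethyloct-6-en-2-ol
Product: 22 (Z)-2,6-dimethyl-8-(tributylstannyl)oct-6-en-2-ol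
Conditions: Bu3SnLi (2.1 equiv, from Bu3SnH and LDA, THF, 0 °C), THF, −78 to −40 °C; H2O
Reagents that add atoms: tributylstannyllithium, [Li][Sn](CCCC)(CCCC)CCCC
Why: SN2 displacement of the primary allylic chloride by the stannyl anion (one equivalent is consumed by the free hydroxyl) should give the linear allylstannane with the Z alkene retained.

Step 12
Reactants: 16 (S)-2-{2-bromo-3,4-bis[(tert-butoxycarbonyl)oxy]phenyl}-5,7-bis(methoxymethoxy)chroman-4-one; 22 (Z)-2,6-dimethyl-8-(tributylstannyl)oct-6-en-2-ol
Product: 23 (S)-2-{3,4-bis[(tert-butoxycarbonyl)oxy]-2-[(2Z)-7-hydroxy-3,7-dimethyloct-2-en-1-yl]phenyl}-5,7-bis(methoxymethoxy)chroman-4-one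
Conditions: Pd[P(t-Bu)3]2 (5 mol %), toluene (degassed), 70–80 °C
Reagents that add atoms: none
Why: Migita–Kosugi–Stille coupling: the bulky electron-rich Pd(0) inserts into the hindered aryl bromide, the allylstannane transmetalates and reductive elimination at the less substituted allyl terminus gives the linear allylarene under neutral conditions that spare the ketone, carbonates, acetals, free tertiary alcohol and C2, with the Z geometry expected to persist because isomerisation would need a tertiary σ-allyl palladium species.

Step 13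
Reactants: 23 (S)-2-{3,4-bis[(tert-butoxycarbonyl)oxy]-2-[(2Z)-7-hydroxy-3,7-dimethyloct-2-en-1-yl]phenyl}-5,7-bis(methoxymethoxy)chroman-4-one
Product: 24 (2S)-2-{3,4-dihydroxy-2-[(2Z)-7-hydroxy-3,7-dimethyloct-2-en-1-yl]phenyl}-5,7-dihydroxy-2,3-dihydro-4H-chromen-4-one
Conditions: HCl (from AcCl) in MeOH (about 0.5 M), Ar, 0 to 30 °C
Reagents that add atoms: none
Why: Mild acid-catalysed methanolysis should cleave the two aryl MOM acetals and the two aryl tert-butyl carbonates in one operation without epimerising C2, dehydrating the tertiary alcohol or cyclising the ortho-allyl phenol, which need stronger acid.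

## Compound list

1 | phloroglucinol (benzene-1,3,5-triol) | Oc1cc(O)cc(O)c1 | starting material
2 | 3,5-bis(methoxymethoxy)phenol | COCOc1cc(O)cc(OCOC)c1 | intermediate
3 | 3,5-bis(methoxymethoxy)phenyl N-isopropylcarbamate | COCOc1cc(OCOC)cc(OC(=O)NC(C)C)c1 | intermediate
4 | 3,5-bis(methoxymethoxy)phenyl N-(tert-butyldimethylsilyl)-N-isopropylcarbamate | COCOc1cc(OCOC)cc(OC(=O)N(C(C)C)[Si](C)(C)C(C)(C)C)c1 | intermediate
5 | 2-lithio-3,5-bis(methoxymethoxy)phenyl N-(tert-butyldimethylsilyl)-N-isopropylcarbamate | COCOc1cc(OC(=O)N(C(C)C)[Si](C)(C)C(C)(C)C)c([Li])c(OCOC)c1 | intermediate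
6 | 3,5-bis(methoxymethoxy)-2-(trimethylsilyl)phenyl N-(tert-butyldimethylsilyl)-N-isopropylcarbamate | COCOc1cc(OC(=O)N(C(C)C)[Si](C)(C)C(C)(C)C)c([Si](C)(C)C)c(OCOC)c1 | intermediate
7 | 3,5-bis(methoxymethoxy)-2-(trimethylsilyl)phenyl N-isopropylcarbamate | COCOc1cc(OC(=O)NC(C)C)c([Si](C)(C)C)c(OCOC)c1 | intermediate
8 | 3,5-bis(methoxymethoxy)-2-(trimethylsilyl)phenol (present as its DBU salt) | COCOc1cc(O)c([Si](C)(C)C)c(OCOC)c1 | intermediate
9 | 3,5-bis(methoxymethoxy)-2-(trimethylsilyl)phenyl trifluoromethanesulfonate | COCOc1cc(OCOC)c([Si](C)(C)C)c(OS(=O)(=O)C(F)(F)F)c1 | intermediate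
10 | 2-bromo-3-hydroxy-4-methoxybenzaldehyde | COc1ccc(C=O)c(Br)c1O | starting material
11 | 2-bromo-3,4-dihydroxybenzaldehyde | O=Cc1ccc(O)c(O)c1Br | intermediate
12 | 2-bromo-3,4-bis[(tert-butoxycarbonyl)oxy]benzaldehyde | O=Cc1ccc(OC(=O)OC(C)(C)C)c(OC(=O)OC(C)(C)C)c1Br | intermediate
13 | (S)-4-{2-bromo-3,4-bis[(tert-butoxycarbonyl)oxy]phenyl}oxetan-2-one | Brc1c([C@@H]2CC(=O)O2)ccc(OC(=O)OC(C)(C)C)c1OC(=O)OC(C)(C)C | intermediate
14 | 3,5-bis(methoxymethoxy)benzyne (1,2-didehydro-3,5-bis(methoxymethoxy)benzene) | COCOC1=CC(OCOC)=CC#C1 | intermediate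
15 | O-aryl oxetanium / aryl carbanion zwitterion (O1 of the lactone bonded to the aryne carbon distal to OMOM, carbanion ortho to OMOM) | Brc1c([C@@H]2CC(=O)[O+]2c2cc(OCOC)cc(OCOC)[c-]2)ccc(OC(=O)OC(C)(C)C)c1OC(=O)OC(C)(C)C | intermediate
16 | (S)-2-{2-bromo-3,4-bis[(tert-butoxycarbonyl)oxy]phenyl}-5,7-bis(methoxymethoxy)chroman-4-one | Brc1c([C@@H]2CC(=O)c3c(OCOC)cc(OCOC)cc3O2)ccc(OC(=O)OC(C)(C)C)c1OC(=O)OC(C)(C)C | intermediate
17 | neryl acetate, (2Z)-3,7-dimethylocta-2,6-dien-1-yl acetate | C/C(=C/COC(C)=O)CCC=C(C)C | starting material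
18 | (Z)-6-(acetoxymercurio)-7-hydroxy-3,7-dimethyloct-2-en-1-yl acetate (racemic at C6) | C/C(=C/COC(C)=O)CCC([Hg]OC(C)=O)C(C)(C)O | intermediate
19 | (Z)-7-hydroxy-3,7-dimethyloct-2-en-1-yl acetate | C/C(=C/COC(C)=O)CCCC(C)(C)O | intermediate
20 | (Z)-3,7-dimethyloct-2-ene-1,7-diol | C/C(=C/CO)CCCC(C)(C)O | intermediate
21 | (Z)-8-chloro-2,6-dimethyloct-6-en-2-ol | C/C(=C/CCl)CCCC(C)(C)O | intermediate
22 | (Z)-2,6-dimethyl-8-(tributylstannyl)oct-6-en-2-ol | C/C(=C/C[Sn](CCCC)(CCCC)CCCC)CCCC(C)(C)O | intermediate
23 | (S)-2-{3,4-bis[(tert-butoxycarbonyl)oxy]-2-[(2Z)-7-hydroxy-3,7-dimethyloct-2-en-1-yl]phenyl}-5,7-bis(methoxymethoxy)chroman-4-one | C/C(=C/Cc1c([C@@H]2CC(=O)c3c(OCOC)cc(OCOC)cc3O2)ccc(OC(=O)OC(C)(C)C)c1OC(=O)OC(C)(C)C)CCCC(C)(C)O | intermediate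
24 | (2S)-2-{3,4-dihydroxy-2-[(2Z)-7-hydroxy-3,7-dimethyloct-2-en-1-yl]phenyl}-5,7-dihydroxy-2,3-dihydro-4H-chromen-4-one | C/C(=C/Cc1c([C@@H]2CC(=O)c3c(O)cc(O)cc3O2)ccc(O)c1O)CCCC(C)(C)O | target

## Step count and risks

Total step count: 13. Longest linear sequence: 7 steps (steps 1, 2, 3, 4, 8, 12, 13).

Steps most likely to fail:

1. Step 8 (Proposed new method). The aryne may be captured through the carbonyl oxygen of the lactone, or not by the lactone at all. The lactone may also lose its configuration under the fluoride conditions by β-elimination to a cinnamate or by benzylic ionisation, and a tert-butyl carbonate may be cleaved by fluoride. Fallback with known chemistry: it sets out from aldehyde 12, which is taken through the step-7 cycloaddition with the pseudoenantiomeric alkaloid to give (R)-4-{2-bromo-3,4-bis[(tert-butoxycarbonyl)oxy]phenyl}oxetan-2-one F1. The caesium phenoxide of 2 (Cs2CO3, DMF, 0 °C) opens this lactone at the benzylic carbon by SN2 with inversion, the classical β-aryloxy acid synthesis, to give (S)-3-{2-bromo-3,4-bis[(tert-butoxycarbonyl)oxy]phenyl}-3-[3,5-bis(methoxymethoxy)phenoxy]propanoic acid F2. The acid is converted into its chloride with Ghosez's reagent and closed by intramolecular Friedel–Crafts acylation (catalytic ZnCl2, CH2Cl2, −20 °C) onto the electron-rich ring, whose two positions ortho to the ether oxygen are equivalent. The fallback comes back to the route at 16.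

2. Step 7. The cycloaddition may be sluggish or poorly face-selective with a hindered, ortho-substituted aromatic aldehyde, and the aryl β-lactone may decarboxylate on isolation. Fallback: it sets out from 12, which is homologated with allyl diazoacetate and catalytic SnCl2 (Roskamp reaction) to allyl 3-{2-bromo-3,4-bis[(tert-butoxycarbonyl)oxy]phenyl}-3-oxopropanoate F3. Noyori transfer hydrogenation (RuCl[(S,S)-TsDPEN](p-cymene), HCO2H/Et3N; the catalyst antipode expected by analogy with aryl ketones) should give allyl (S)-3-{2-bromo-3,4-bis[(tert-butoxycarbonyl)oxy]phenyl}-3-hydroxypropanoate F4. Deallylation with Pd(PPh3)4 and N-methylaniline gives (S)-3-{2-bromo-3,4-bis[(tert-butoxycarbonyl)oxy]phenyl}-3-hydroxypropanoic acid F5 without base that would attack the carbonates. Lactonisation by carboxyl activation (PhSO2Cl, pyridine, 0 °C) closes the ring with retention at the carbinol carbon. The fallback comes back to the route at 13.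

3. Step 12. Oxidative addition at the doubly ortho-substituted bromide may be slow, and the allyl group may be transferred with allylic transposition (branched isomer) or with Z/E isomerisation through π-allyl palladium intermediates. Fallback with reversed polarity: it sets out from 16, which is converted by Miyaura borylation (B2pin2, Pd(dppf)Cl2, KOAc, dioxane, 80 °C) into (S)-2-{3,4-bis[(tert-butoxycarbonyl)oxy]-2-(4,4,5,5-tetramethyl-1,3,2-dioxaborolan-2-yl)phenyl}-5,7-bis(methoxymethoxy)chroman-4-one F6. This arylboronate is coupled with the allylic chloride 21 under palladium catalysis (Pd2(dba)3, PPh3, K3PO4, THF/H2O, rt), where the aryl group is delivered to the less hindered allyl terminus. The fallback comes back to the route at 23.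

Further compounds

F1 | step 8 | (R)-4-{2-bromo-3,4-bis[(tert-butoxycarbonyl)oxy]phenyl}oxetan-2-one | Brc1c([C@H]2CC(=O)O2)ccc(OC(=O)OC(C)(C)C)c1OC(=O)OC(C)(C)C
F2 | step 8 | (S)-3-{2-bromo-3,4-bis[(tert-butoxycarbonyl)oxy]phenyl}-3-[3,5-bis(methoxymethoxy)phenoxy]propanoic acid | Brc1c([C@H](CC(=O)O)Oc2cc(OCOC)cc(OCOC)c2)ccc(OC(=O)OC(C)(C)C)c1OC(=O)OC(C)(C)C
F3 | step 7 | allyl 3-{2-bromo-3,4-bis[(tert-butoxycarbonyl)oxy]phenyl}-3-oxopropanoate | C=CCOC(=O)CC(=O)c1ccc(OC(=O)OC(C)(C)C)c(OC(=O)OC(C)(C)C)c1Br
F4 | step 7 | allyl (S)-3-{2-bromo-3,4-bis[(tert-butoxycarbonyl)oxy]phenyl}-3-hydroxypropanoate | C=CCOC(=O)C[C@H](O)c1ccc(OC(=O)OC(C)(C)C)c(OC(=O)OC(C)(C)C)c1Br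
F5 | step 7 | (S)-3-{2-bromo-3,4-bis[(tert-butoxycarbonyl)oxy]phenyl}-3-hydroxypropanoic acid | OC(=O)C[C@H](O)c1ccc(OC(=O)OC(C)(C)C)c(OC(=O)OC(C)(C)C)c1Br
F6 | step 12 | (S)-2-{3,4-bis[(tert-butoxycarbonyl)oxy]-2-(4,4,5,5-tetramethyl-1,3,2-dioxaborolan-2-yl)phenyl}-5,7-bis(methoxymethoxy)chroman-4-one | CC1(C)OB(OC1(C)C)c1c([C@@H]2CC(=O)c3c(OCOC)cc(OCOC)cc3O2)ccc(OC(=O)OC(C)(C)C)c1OC(=O)OC(C)(C)C
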